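**Retrosynthetic overview**
- Feature: the target is one 29-membered lactone ring (ring oxygen, carbonyl C1, then C2–C28 as 27 unbranched methylenes) with no substituent and no stereocentre. Every C–C bond far from the ester is therefore an equivalent closure site, and C13–C14 is chosen because two natural Z-fatty chains end exactly there.
- Last disconnection: the C13–C14 single bond is traced back to a C13=C14 ring olefin, whose geometry is erased by hydrogenation.
- Key disconnection: the C13=C14 olefin is opened by retro-ring-closing metathesis to the wax ester of erucic acid (olefin at C13 of the acyl chain) and nervonyl alcohol (olefin at C15 of the alkyl chain), with octadec-9-ene as the leaving fragment.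
- The ester C–O bond is cut to erucic acid and nervonyl alcohol; the alcohol comes from nervonic acid by hydride reduction.
- Ring order: the only ring, the 29-membered lactone, is closed in step 3.

Key step: step 3

Remark on the chemistry: both fatty acids are taken as homologue-pure and positionally pure Z-isomers, because chain-length or double-bond-position impurities would end up as ring-size homologues of the target.

**Route**

Step 1
Reactants: 1 nervonic acid, (Z)-tetracos-15-enoic acid
Product: 2 nervonyl alcohol, (Z)-tetracos-15-en-1-ol
Conditions: LiAlH4, THF, 0 °C to reflux; then H2O, 0 °C, filtration through Celite
Reagents that add atoms: none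
Why: Hydride reduction of a carboxylic acid to the primary alcohol with LiAlH4; the isolated Z-olefin at C15 is inert to nucleophilic hydride, so its position and geometry should be unchanged.

Step 2
Reactants: 2 nervonyl alcohol, (Z)-tetracos-15-en-1-ol; 3 erucic acid, (Z)-docos-13-enoic acid
Product: 4 (Z)-tetracos-15-en-1-yl (Z)-docos-13-enoate
Conditions: N,N'-dicyclohexylcarbodiimide, DMAP (cat.), CH2Cl2, 0 °C to rt
Reagents that add atoms: none
Why: Steglich esterification, in which the carbodiimide activates the acid and DMAP relays the acyl group to the unhindered primary alcohol under neutral conditions, so neither Z-olefin should migrate and no stereocentre is involved.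

Step 3
Reactants: 4 (Z)-tetracos-15-en-1-yl (Z)-docos-13-enoate
Product: 5 1-oxacyclononacos-14-en-2-one (E and Z mixture)
Conditions: second-generation Grubbs catalyst RuCl2(=CHPh)(PCy3)(H2IMes) (5 mol %), 1,4-benzoquinone (10 mol %), CH2Cl2 (1 mM in 4), 40 °C; then ethyl vinyl ether
Reagents that add atoms: none
Why: Olefin metathesis through ruthenacyclobutanes: the benzylidene of the catalyst undergoes [2+2] cycloaddition and cycloreversion with one Z-olefin of 4 to leave a ruthenium alkylidene on the ester-bearing chain, and this carbene adds across the second olefin of the same molecule to release the ring and a nonylidene carbene that carries the cycle on and ends as octadec-9-ene. The closest known reaction type is ring-closing olefin metathesis to large macrolactones, including closures of fatty di-olefins in which an internal olefin and not ethene is the leaving fragment. The single ring, the 29-membered lactone, is closed end to end by forming the C13=C14 double bond (ring positions 14 and 15), a site separated from the ester by eleven methylenes on the acyl side and fourteen on the alkoxy side, so the ester can neither chelate nor deactivate the carbene. No stereocentre is formed, and the olefin should arise as an E and Z mixture, which is of no consequence because step 4 removes it. The selectivity needed is ring against chain: since octadec-9-ene stays in solution the step is an equilibrium, and the strain-free unbranched chain together with the 1 mM dilution should hold the concentration below the effective molarity of the ring, so that acyclic and cyclic oligomers formed on the way are cut back to the monomeric lactone by the same reversible metathesis. The second need is ring-size fidelity, which rests on the olefins staying at C13 and C15; 1,4-benzoquinone is added to intercept ruthenium hydrides that would otherwise walk the double bonds and give ring homologues.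

Step 4
Reactants: 5 1-oxacyclononacos-14-en-2-one (E and Z mixture)
Product: 6 octacosanolide, 1-oxacyclononacosan-2-one
Conditions: H2 (1 atm), palladium on carbon (Pd/C, 10 wt %), EtOAc, rt
Reagents that add atoms: none
Why: Heterogeneous catalytic hydrogenation of an unhindered 1,2-disubstituted olefin, in which both geometric isomers of 5 converge on the same saturated ring and the lactone C–O bond, being neither allylic nor benzylic, should not be hydrogenolysed.

**Compound list**

1 | nervonic acid, (Z)-tetracos-15-enoic acid | CCCCCCCC/C=C\CCCCCCCCCCCCCC(=O)O | starting material
2 | nervonyl alcohol, (Z)-tetracos-15-en-1-ol | CCCCCCCC/C=C\CCCCCCCCCCCCCCO | intermediate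
3 | erucic acid, (Z)-docos-13-enoic acid | CCCCCCCC/C=C\CCCCCCCCCCCC(=O)O | starting material
4 | (Z)-tetracos-15-en-1-yl (Z)-docos-13-enoate | CCCCCCCC/C=C\CCCCCCCCCCCC(=O)OCCCCCCCCCCCCCC/C=C\CCCCCCCC | intermediate
5 | 1-oxacyclononacos-14-en-2-one (E and Z mixture) | O=C1CCCCCCCCCCCC=CCCCCCCCCCCCCCCO1 | intermediate
6 | octacosanolide, 1-oxacyclononacosan-2-one | O=C1CCCCCCCCCCCCCCCCCCCCCCCCCCCO1 | target

**Totals**

Total step count: 4. Longest linear sequence: 4 steps (1 → 2 → 4 → 5 → 6).

**Steps most likely to fail**

Step 3 (ring-closing metathesis). Three processes may go wrong. The ring–chain equilibrium may stall short of full conversion because the expelled octadec-9-ene is not removed and can re-open the ring. Intermolecular metathesis may divert material into acyclic and cyclic oligomers if the dilution is not sufficient. Hydride-mediated double-bond migration before closure would contract or expand the ring by one carbon. Fallback: setting out from 4, ethenolysis with ethylene and the first-generation Grubbs catalyst RuCl2(=CHPh)(PCy3)2 in CH2Cl2 at 40 °C would cut both internal olefins to vinyl groups. This gives hexadec-15-en-1-yl tetradec-13-enoate F1 and two equivalents of dec-1-ene, which is removed by distillation. Ring-closing metathesis of F1 with the second-generation Grubbs catalyst RuCl2(=CHPh)(PCy3)(H2IMes) at high dilution under an argon sparge then loses ethene irreversibly and comes back to the route at 5.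

Step 2 (esterification). The carbodiimide-activated acid may rearrange by O-to-N acyl migration to an unreactive N-acylurea, and dicyclohexylurea may co-elute with the waxy, non-polar ester. Fallback: setting out from 3, oxalyl chloride with catalytic DMF in CH2Cl2 would give (Z)-docos-13-enoyl chloride F2, which is not purified. It is then acylated onto alcohol 2 in CH2Cl2 with pyridine at 0 °C, and the sequence comes back to the route at 4.

Step 4 (hydrogenation). Saturation may stay incomplete through poisoning of the palladium surface by ruthenium or quinone residues carried over from step 3, or through crystallisation of the waxy macrolide onto the catalyst; traces of unsaturated ring would be hard to separate. Fallback: setting out from 5, metal-free diimide reduction (p-toluenesulfonyl hydrazide, NaOAc, aqueous 1,2-dimethoxyethane, reflux) transfers H2 to the olefin in a concerted way and comes back to the route at 6. No new compound arises on this way (F0).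

**Further compounds**

F1 | step 3 | hexadec-15-en-1-yl tetradec-13-enoate | C=CCCCCCCCCCCCC(=O)OCCCCCCCCCCCCCCC=C
F2 | step 2 | (Z)-docos-13-enoyl chloride | CCCCCCCC/C=C\CCCCCCCCCCCC(=O)Cl
F0 | step 4 | none | none
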